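**Retrosynthetic overview** (ring A = the furan-2,5-dione that carries CH2OH; ring B = the furan-2,5-dione that carries the 2-oxohexyl chain)
1. The target comes from a precursor with a TBDPS ether on the CH2OH, ring B as its di-tert-butyl maleate, the ketone as a dioxolane and an E-alkene in the future pentyl chain. These are released by hydrogenation, acidolysis and fluoride.
2. Key disconnection: the CH2–CH bond between ring A and the stereocentre. It is made by a decarboxylative Ireland–Claisen rearrangement of an allylic ester that ties the two halves together, and the tether leaves as CO2.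
3. Enabling feature: the exocyclic CH2 on C3 of ring A is the γ-carbon of the ring C3=C4–C5=O unit. It can therefore carry a temporary CO2R group, is acidified by it, and sheds it as CO2. The stereocentre is the allyl terminus of a ring-B–CH=CH–CH(O)–Pr unit whose C=C moves into the pentyl chain.
4. The ester is split into a ring-A acetic acid and a ring-B (S)-allylic alcohol. Both come from di-tert-butyl dibromomaleate by two successive Pd couplings.
5. Ring order: the dioxolane (temporary) first, then ring A before the union, then ring B after the union.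

Key step: step 12

Assumption: the hydroxymethyl anhydride as drawn is taken as the isolable form of the target. Direct acyl transfer to the isomeric butenolide acid would need a tetrahedral intermediate with a bridgehead C=C, so only long contact with water or base after the last step has to be avoided.

**Step 1**
Reactants: 1 2,3-dibromomaleic acid
Product: 2 di-tert-butyl 2,3-dibromomaleate
Conditions: Cl3CC(=NH)OtBu (4 equiv), CH2Cl2/cyclohexane, rt
Reagents that add atoms: tert-butyl 2,2,2-trichloroacetimidate, CC(C)(C)OC(=N)C(Cl)(Cl)Cl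
Why: Imidate tert-butylation alkylates the carboxyl oxygens without activating the acyl carbons, so the cis-diacid cannot escape into its anhydride and the alkene geometry is kept.

**Step 2**
Reactants: 3 2-bromo-N-methoxy-N-methylacetamide; 4 butylmagnesium chloride
Product: 5 1-bromohexan-2-one
Conditions: THF, −78 → −30 °C; 1 M HCl
Reagents that add atoms: none
Why: Weinreb ketone synthesis, in which the chelated tetrahedral adduct stops at the ketone stage and places bromine unambiguously on the terminal carbon.

**Step 3**
Reactants: 5 1-bromohexan-2-one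
Product: 6 2-(bromomethyl)-2-butyl-1,3-dioxolane
Conditions: HOCH2CH2OH, p-TsOH (cat.), toluene, reflux, Dean–Stark
Reagents that add atoms: ethane-1,2-diol, OCCO
Why: Acid-catalysed ketalisation with azeotropic removal of water masks the ketone and removes the acidic CH2C=O protons of the future side chain.

**Step 4**
Reactants: 6 2-(bromomethyl)-2-butyl-1,3-dioxolane; 2 di-tert-butyl 2,3-dibromomaleate
Product: 8 di-tert-butyl 2-bromo-3-[(2-butyl-1,3-dioxolan-2-yl)methyl]maleate, via alkylzinc bromide 7 (not isolated)
Conditions: Zn, LiCl, THF, 45 °C; then 2 (1.5 equiv), Pd(OAc)2/SPhos (cat.), THF, 25 → 45 °C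
Reagents that add atoms: none
Why: Zinc insertion followed by Negishi coupling, in which the organozinc has no β-hydrogen, resembles the stable (1,3-dioxolan-2-ylmethyl)zinc bromide, and leaves a more hindered and electron-richer C–Br bond that favours mono-substitution.

**Step 5**
Reactants: 8 bromo ketal maleate; 9 hex-1-en-3-one
Product: 10 di-tert-butyl 2-[(2-butyl-1,3-dioxolan-2-yl)methyl]-3-[(1E)-3-oxohex-1-en-1-yl]maleate
Conditions: Pd(OAc)2 (cat.), Bu4NCl, NaHCO3, DMF, 60 °C
Reagents that add atoms: none
Why: Mizoroki–Heck reaction, in which oxidative addition into the electron-poor C–Br bond, insertion at the unsubstituted enone terminus and syn β-hydride elimination should give the E-dienone with the maleate geometry retained.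

**Step 6**
Reactants: 10 dienone
Product: 11 di-tert-butyl 2-[(2-butyl-1,3-dioxolan-2-yl)methyl]-3-[(1E,3S)-3-hydroxyhex-1-en-1-yl]maleate
Conditions: (R)-Me-CBS (0.2 equiv), catecholborane, toluene, −78 °C; MeOH, aq. work-up
Reagents that add atoms: none
Why: Corey–Bakshi–Shibata reduction, in which the ketone binds the (R)-oxazaborolidine–borane complex with the dienyl group as the large and propyl as the small substituent, so hydride reaches the face that gives the (S)-alcohol, and catecholborane at −78 °C favours 1,2- over conjugate reduction.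

**Step 7**
Reactants: 2 di-tert-butyl 2,3-dibromomaleate; 12 (tributylstannyl)methanol
Product: 13 di-tert-butyl 2-bromo-3-(hydroxymethyl)maleate
Conditions: 2 (1.5 equiv), Pd(PPh3)4 (cat.), dioxane, 90 °C
Reagents that add atoms: none
Why: Stille coupling with selective transfer of the hydroxymethyl group, whose CH2OH lies trans to the distal ester in the maleate geometry and so cannot lactonise, while the excess of 2 limits double coupling.

**Step 8**
Reactants: 13 bromo alcohol
Product: 14 di-tert-butyl 2-bromo-3-{[(tert-butyldiphenylsilyl)oxy]methyl}maleate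
Conditions: TBDPSCl, imidazole, DMF, rt
Reagents that add atoms: tert-butylchlorodiphenylsilane, CC(C)(C)[Si](Cl)(c1ccccc1)c1ccccc1
Why: Standard silylation of a primary alcohol with a group chosen because it survives the two later trifluoroacetic acid steps and leaves with fluoride under non-basic conditions.

**Step 9**
Reactants: 14 bromo silyl ether; 15 (2-tert-butoxy-2-oxoethyl)zinc chloride
Product: 16 di-tert-butyl 2-(2-tert-butoxy-2-oxoethyl)-3-{[(tert-butyldiphenylsilyl)oxy]methyl}maleate
Conditions: 15 (2.2 equiv), Pd(dba)2/QPhos (cat.), THF, rt; aq. NH4Cl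
Reagents that add atoms: none
Why: Negishi-type cross-coupling of a Reformatsky reagent with a vinyl bromide, after which the acidic product rests as a stabilised zinc dienolate (made by the second equivalent of 15) until work-up.

**Step 10**
Reactants: 16 tri-tert-butyl ester
Product: 17 2-[4-{[(tert-butyldiphenylsilyl)oxy]methyl}-2,5-dioxo-2,5-dihydrofuran-3-yl]acetic acid
Conditions: TFA/CH2Cl2 (1:2), 0 °C → rt; toluene azeotrope; used at once
Reagents that add atoms: none
Why: Acidolysis of the three tert-butyl esters (E1 loss of isobutene), after which the cis-1,2-diacid closes spontaneously to the tetrasubstituted maleic anhydride and leaves the CH2CO2H arm free, as in cis-aconitic anhydride.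

**Step 11**
Reactants: 11 (S)-allylic alcohol; 17 ring-A acetic acid
Product: 18 (1E,3S)-allylic ester of 17 with 11
Conditions: DCC, DMAP (5 mol %), CH2Cl2, −10 → 0 °C
Reagents that add atoms: none
Why: Steglich esterification, in which the activated side-chain carboxyl is far more electrophilic than the tetrasubstituted ring anhydride (whose opening by a secondary alcohol is slow and reversible) and the carbinol C–O bond is not touched, so (S) is retained.

**Step 12**
Reactants: 18 allylic ester
Product: 22 di-tert-butyl 2-[(2-butyl-1,3-dioxolan-2-yl)methyl]-3-[(2S,3E)-1-(ring A silyl ether)hept-3-en-2-yl]maleate, via silyl ketene acetal 19 (not isolated), via rearranged silyl ester 20 (not isolated), via free acid 21 (not isolated)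
Conditions: N,O-bis(trimethylsilyl)acetamide (BSA, 3 equiv), toluene, 23 → 110 °C; then H2O (10 equiv), AcOH (1 equiv), KOAc (0.2 equiv), THF, 50 °C
Reagents that add atoms: none
Why: BSA silylates the doubly activated CH2 of 18 (α to the tether ester and γ to the ring C=O through the ring C=C) without an ionic base, ketene acetal 19 undergoes a [3,3]-sigmatropic shift through a chair transition state to silyl ester 20, and water then frees acid 21, a vinylogous β-keto acid that loses CO2 while the acetate buffer returns the C=C to the endocyclic tetrasubstituted position of the anhydride. The closest known reaction types are the decarboxylative Ireland–Claisen rearrangement of allyl esters of acceptor-substituted acetic acids (BSA, KOAc), the Carroll rearrangement and the thermal decarboxylation of 2-(carboxymethyl)maleic anhydrides. No ring is closed: the only cyclic array is the six-membered pericyclic transition state, and the anhydride, the dioxolane and the maleate are spectators. The new stereocentre is fixed by suprafacial 1,3-chirality transfer from the (S)-carbinol carbon across the E-alkene with propyl pseudo-equatorial, which should give the E-alkene and the (S) descriptor in 22 (the same spatial arrangement is (R) once the alkene is saturated), whereas ketene acetal geometry and chair versus boat only affect the carboxyl-bearing carbon, which ends as CH2. The shift has to win over 5-exo conjugate addition of the same carbon to the dienyl diester, over loss of the allylic carboxylate and over migration of the new skipped alkene, and this is secured by the neutral ketene acetal (no free enolate), the s-trans ester that disfavours lactone closure, the two tert-butyl esters that twist the diene out of conjugation, the ketal that removes the acidic CH2C=O protons and the weakly acidic buffered second stage. Silylation on the ring carbonyl oxygen is unproductive but reversible, so only the tether ketene acetal drains the equilibrium.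

**Step 13**
Reactants: 22 skipped diene
Product: 23 di-tert-butyl 2-[(2-butyl-1,3-dioxolan-2-yl)methyl]-3-[(2R)-1-(ring A silyl ether)heptan-2-yl]maleate
Conditions: H2 (3 atm), RhCl(PPh3)3 (10 mol %), benzene/THF, 40 °C
Reagents that add atoms: none
Why: Homogeneous hydrogenation with RhCl(PPh3)3 reduces the 1,2-disubstituted alkene but not the two tetrasubstituted electron-poor C=C bonds and causes little alkene migration, so the stereocentre is kept.

**Step 14**
Reactants: 23 saturated diester ketal
Product: 24 (R)-bis-anhydride ketone TBDPS ether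
Conditions: TFA/CH2Cl2/H2O (10:10:1), 0 °C → rt; toluene azeotrope
Reagents that add atoms: water, O
Why: Acidolysis of the two tert-butyl esters, spontaneous closure of ring B and hydrolysis of the dioxolane all run under the same acidic conditions, which cannot deprotonate the stereocentre and leave the TBDPS ether in place.

**Step 15**
Reactants: 24 TBDPS ether
Product: 25 target CNP0537712.2
Conditions: HF·pyridine, THF, 0 °C → rt; short cold wash at pH 3–4, rapid filtration through silica
Reagents that add atoms: none
Why: Fluoride-mediated desilylation under acidic, nearly anhydrous conditions, after which the freed CH2OH cannot attack its own anhydride ring because the tetrahedral intermediate would hold a bridgehead C=C.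

**Compound list**
1 | 2,3-dibromomaleic acid (carboxyl groups cis) | OC(=O)/C(Br)=C(/Br)C(=O)O | starting material
2 | di-tert-butyl 2,3-dibromomaleate (esters cis) | CC(C)(C)OC(=O)/C(Br)=C(/Br)C(=O)OC(C)(C)C | intermediate
3 | 2-bromo-N-methoxy-N-methylacetamide | CON(C)C(=O)CBr | starting material
4 | butylmagnesium chloride | CCCC[Mg]Cl | starting material
5 | 1-bromohexan-2-one | CCCCC(=O)CBr | intermediate
6 | 2-(bromomethyl)-2-butyl-1,3-dioxolane | CCCCC1(CBr)OCCO1 | intermediate
7 | [(2-butyl-1,3-dioxolan-2-yl)methyl]zinc bromide | CCCCC1(C[Zn]Br)OCCO1 | intermediate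
8 | di-tert-butyl 2-bromo-3-[(2-butyl-1,3-dioxolan-2-yl)methyl]maleate (esters cis) | CC(C)(C)OC(=O)/C(Br)=C(/CC1(CCCC)OCCO1)C(=O)OC(C)(C)C | intermediate
9 | hex-1-en-3-one | CCCC(=O)C=C | starting material
10 | di-tert-butyl 2-[(2-butyl-1,3-dioxolan-2-yl)methyl]-3-[(1E)-3-oxohex-1-en-1-yl]maleate | CC(C)(C)OC(=O)/C(CC1(CCCC)OCCO1)=C(/C=C/C(=O)CCC)C(=O)OC(C)(C)C | intermediate
11 | di-tert-butyl 2-[(2-butyl-1,3-dioxolan-2-yl)methyl]-3-[(1E,3S)-3-hydroxyhex-1-en-1-yl]maleate | CC(C)(C)OC(=O)/C(CC1(CCCC)OCCO1)=C(/C=C/[C@@H](O)CCC)C(=O)OC(C)(C)C | intermediate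
12 | (tributylstannyl)methanol | CCCC[Sn](CCCC)(CCCC)CO | starting material
13 | di-tert-butyl 2-bromo-3-(hydroxymethyl)maleate (esters cis) | CC(C)(C)OC(=O)/C(Br)=C(/CO)C(=O)OC(C)(C)C | intermediate
14 | di-tert-butyl 2-bromo-3-{[(tert-butyldiphenylsilyl)oxy]methyl}maleate | CC(C)(C)OC(=O)/C(Br)=C(/CO[Si](c1ccccc1)(c1ccccc1)C(C)(C)C)C(=O)OC(C)(C)C | intermediate
15 | (2-tert-butoxy-2-oxoethyl)zinc chloride | CC(C)(C)OC(=O)C[Zn]Cl | starting material
16 | di-tert-butyl 2-(2-tert-butoxy-2-oxoethyl)-3-{[(tert-butyldiphenylsilyl)oxy]methyl}maleate | CC(C)(C)OC(=O)/C(CC(=O)OC(C)(C)C)=C(/CO[Si](c1ccccc1)(c1ccccc1)C(C)(C)C)C(=O)OC(C)(C)C | intermediate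
17 | 2-[4-{[(tert-butyldiphenylsilyl)oxy]methyl}-2,5-dioxo-2,5-dihydrofuran-3-yl]acetic acid | OC(=O)CC1=C(CO[Si](c2ccccc2)(c2ccccc2)C(C)(C)C)C(=O)OC1=O | intermediate
18 | ester of acid 17 with the (3S)-hydroxy group of 11 (E-alkene, esters of ring B cis) | CC(C)(C)OC(=O)/C(CC1(CCCC)OCCO1)=C(/C=C/[C@@H](OC(=O)CC1=C(CO[Si](c2ccccc2)(c2ccccc2)C(C)(C)C)C(=O)OC1=O)CCC)C(=O)OC(C)(C)C | intermediate
19 | trimethylsilyl ketene acetal of 18 ((S)-carbinol; ketene acetal geometry not defined and without consequence) | CC(C)(C)OC(=O)/C(CC1(CCCC)OCCO1)=C(/C=C/[C@@H](OC(O[Si](C)(C)C)=CC1=C(CO[Si](c2ccccc2)(c2ccccc2)C(C)(C)C)C(=O)OC1=O)CCC)C(=O)OC(C)(C)C | intermediate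
20 | trimethylsilyl (3R,4E)-2-(ring A silyl ether)-3-(ring B diester)oct-4-enoate, epimers at C2 | CCC/C=C/[C@H](C(C(=O)O[Si](C)(C)C)C1=C(CO[Si](c2ccccc2)(c2ccccc2)C(C)(C)C)C(=O)OC1=O)/C(C(=O)OC(C)(C)C)=C(\CC1(CCCC)OCCO1)C(=O)OC(C)(C)C | intermediate
21 | (3R,4E)-2-(ring A silyl ether)-3-(ring B diester)oct-4-enoic acid, epimers at C2 | CCC/C=C/[C@H](C(C(=O)O)C1=C(CO[Si](c2ccccc2)(c2ccccc2)C(C)(C)C)C(=O)OC1=O)/C(C(=O)OC(C)(C)C)=C(\CC1(CCCC)OCCO1)C(=O)OC(C)(C)C | intermediate
22 | di-tert-butyl 2-[(2-butyl-1,3-dioxolan-2-yl)methyl]-3-[(2S,3E)-1-(4-{[(tert-butyldiphenylsilyl)oxy]methyl}-2,5-dioxo-2,5-dihydrofuran-3-yl)hept-3-en-2-yl]maleate | CCC/C=C/[C@H](CC1=C(CO[Si](c2ccccc2)(c2ccccc2)C(C)(C)C)C(=O)OC1=O)/C(C(=O)OC(C)(C)C)=C(\CC1(CCCC)OCCO1)C(=O)OC(C)(C)C | intermediate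
23 | di-tert-butyl 2-[(2-butyl-1,3-dioxolan-2-yl)methyl]-3-[(2R)-1-(4-{[(tert-butyldiphenylsilyl)oxy]methyl}-2,5-dioxo-2,5-dihydrofuran-3-yl)heptan-2-yl]maleate | CCCCC[C@H](CC1=C(CO[Si](c2ccccc2)(c2ccccc2)C(C)(C)C)C(=O)OC1=O)/C(C(=O)OC(C)(C)C)=C(\CC1(CCCC)OCCO1)C(=O)OC(C)(C)C | intermediate
24 | 3-[(2R)-1-(4-{[(tert-butyldiphenylsilyl)oxy]methyl}-2,5-dioxo-2,5-dihydrofuran-3-yl)heptan-2-yl]-4-(2-oxohexyl)furan-2,5-dione | CCCCC[C@H](CC1=C(CO[Si](c2ccccc2)(c2ccccc2)C(C)(C)C)C(=O)OC1=O)C1=C(CC(=O)CCCC)C(=O)OC1=O | intermediate
25 | 3-[(2R)-1-[4-(hydroxymethyl)-2,5-dioxo-2,5-dihydrofuran-3-yl]heptan-2-yl]-4-(2-oxohexyl)furan-2,5-dione | CCCCC[C@H](CC1=C(CO)C(=O)OC1=O)C1=C(CC(=O)CCCC)C(=O)OC1=O | target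

**Total step count:** 15. **Longest linear sequence:** 10 steps (1, 7–15 or 2–6, 11–15).

**Steps most likely to fail**

1. **Step 12.**
   - **Risk:** Both reacting termini lose conjugation in the shift, so it may be slow. Conjugate addition of the nucleophilic carbon to the dienyl diester may then take over. The new alkene may also migrate into conjugation, with loss of configuration, while CO2 leaves.
   - **Fallback (sets out from 18, returns at 23):** 18 is silylated under neutral conditions with N-(tert-butyldimethylsilyl)-N-methyltrifluoroacetamide to the tert-butyldimethylsilyl ketene acetal F1. This is heated in toluene to the isolable rearranged silyl ester F2. Hydrogenation with RhCl(PPh3)3 gives the saturated silyl ester F3. AcOH/H2O/THF then frees the saturated acid F4, which loses CO2 on warming to give 23.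
   - **What changes:** Bond formation and CO2 loss are separated by the hydrogenation. No enol-type intermediate exists while the C–H at the stereocentre is doubly allylic.

2. **Step 11.**
   - **Risk:** Acyl transfer from the ring anhydride to the alcohol, or loss of CO2 from the activated acid, may compete with ester formation.
   - **Fallback (sets out from 10 and 17, returns at 18):** 10 is reduced with the (S)-configured oxazaborolidine and catecholborane to the (R)-allylic alcohol F5. This is joined to 17 by a Mitsunobu esterification (PPh3, DIAD, toluene, 0 °C).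
   - **What changes:** The alcohol is activated instead of the acid, and the carbinol carbon is inverted to (S).

3. **Step 4.**
   - **Risk:** Possible failures are slow zinc insertion at the neopentyl-type bromide, loss of β-alkoxide from the alkylpalladium intermediate, or double substitution of 2.
   - **Fallback (sets out from 2, returns at 8):** Sonogashira coupling of 2 with hex-1-yne gives the bromo enyne F6. Gold(I)-catalysed hydration, with water adding to the alkyne carbon remote from the acceptor, gives the bromo ketone F7. Ketalisation with 1,2-bis(trimethylsilyloxy)ethane and catalytic TMSOTf at low temperature gives 8.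

**Further compounds**
F1 | step 12 | tert-butyldimethylsilyl ketene acetal of 18 | CC(C)(C)OC(=O)/C(CC1(CCCC)OCCO1)=C(/C=C/[C@@H](OC(O[Si](C)(C)C(C)(C)C)=CC1=C(CO[Si](c2ccccc2)(c2ccccc2)C(C)(C)C)C(=O)OC1=O)CCC)C(=O)OC(C)(C)C
F2 | step 12 | tert-butyldimethylsilyl (3R,4E)-2-(ring A silyl ether)-3-(ring B diester)oct-4-enoate, epimers at C2 | CCC/C=C/[C@H](C(C(=O)O[Si](C)(C)C(C)(C)C)C1=C(CO[Si](c2ccccc2)(c2ccccc2)C(C)(C)C)C(=O)OC1=O)/C(C(=O)OC(C)(C)C)=C(\CC1(CCCC)OCCO1)C(=O)OC(C)(C)C
F3 | step 12 | tert-butyldimethylsilyl (3R)-2-(ring A silyl ether)-3-(ring B diester)octanoate, epimers at C2 | CCCCC[C@H](C(C(=O)O[Si](C)(C)C(C)(C)C)C1=C(CO[Si](c2ccccc2)(c2ccccc2)C(C)(C)C)C(=O)OC1=O)/C(C(=O)OC(C)(C)C)=C(\CC1(CCCC)OCCO1)C(=O)OC(C)(C)C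
F4 | step 12 | (3R)-2-(ring A silyl ether)-3-(ring B diester)octanoic acid, epimers at C2 | CCCCC[C@H](C(C(=O)O)C1=C(CO[Si](c2ccccc2)(c2ccccc2)C(C)(C)C)C(=O)OC1=O)/C(C(=O)OC(C)(C)C)=C(\CC1(CCCC)OCCO1)C(=O)OC(C)(C)C
F5 | step 11 | di-tert-butyl 2-[(2-butyl-1,3-dioxolan-2-yl)methyl]-3-[(1E,3R)-3-hydroxyhex-1-en-1-yl]maleate | CC(C)(C)OC(=O)/C(CC1(CCCC)OCCO1)=C(/C=C/[C@H](O)CCC)C(=O)OC(C)(C)C
F6 | step 4 | di-tert-butyl 2-bromo-3-(hex-1-yn-1-yl)maleate (esters cis) | CC(C)(C)OC(=O)/C(Br)=C(/C#CCCCC)C(=O)OC(C)(C)C
F7 | step 4 | di-tert-butyl 2-bromo-3-(2-oxohexyl)maleate (esters cis) | CC(C)(C)OC(=O)/C(Br)=C(/CC(=O)CCCC)C(=O)OC(C)(C)C
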